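## The problem

Kuwanon E (19) is a (2S)-flavanone in which ring A is a 5,7-dihydroxylated benzene ring, ring C a dihydropyranone, and ring B a 2',4'-dihydroxyphenyl group at C2 that carries an (E)-geranyl chain at C5'. The only stereocentre is C2, which bears O1, ring B, H and the C3 methylene; nothing else in the molecule can direct it, so it must be set by a catalyst or reagent. C2 is also fragile: it is benzylic to a ring with ortho and para oxygens and beta to the C4 ketone, so base opens ring C by E1cB to a chalcone and acid can ionise the C2–O1 bond, which rules out closing ring C by a reversible O1–C2 bond formation. The geranyl chain has two electron-rich trisubstituted alkenes, which excludes hydrogenolysis, electrophilic oxidants and strong acids (the 4'-hydroxyl would add to the C2''=C3'' alkene), and its E geometry has to survive. Four phenols must be masked through organolithium and basic steps and released without harming the chain or C2. The enabling feature is that C2 is the beta-oxygenated carbon of an aryl ketone (C4) with an unsubstituted C3 methylene, a masked aldol: its oxygen can be delivered to a chalcone enone by a nucleophilic, catalyst-controlled epoxidation, and the extra C3–O bond can then be removed reductively next to the C4 carbonyl. O1–C8a is an aryl–oxygen bond ortho to that carbonyl, so it can be formed by displacing a fluoride without touching any bond at C2.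

## Retrosynthesis

19 from 18. No skeletal bond is cut; the four phenols are masked as methoxymethyl ethers in 18. Benzyl ethers would need hydrogenolysis, which would saturate the chain. Methyl ethers would need a boron trihalide, which would attack the alkenes. Silyl ethers would not survive the hydroxide-mediated condensation. The forward step only needs a mild acetal cleavage.

18 from 17. The O1–C8a bond is cut, giving the open-chain (S)-aldol 17 with a fluorine on the future C8a. Cutting O1–C2 instead would mean an oxa-Michael closure of a hydroxychalcone (reversible, racemising) or an inverting displacement at the benzylic carbon. The aryl–oxygen cut leaves all four bonds at C2 intact, so the configuration is carried over unchanged. The forward reaction needs the alkoxide of 17 to attack the fluorinated carbon, activated by the ortho carbonyl, faster than it fragments by retro-aldol.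

17 from 16. A C3–O bond is added back, turning the aldol into the trans epoxy ketone 16. A direct enantioselective aldol between 4 and 13 would be an acetate-type addition of a hindered aryl methyl ketone, for which no dependable catalytic control exists. The epoxide route replaces it with a well-controlled alkene oxidation. The forward step needs selective reductive cleavage of the C–O bond alpha to the ketone, leaving the beta C–O bond alone.

16 from 15. Both oxirane C–O bonds are cut, leading to chalcone 15. Electrophilic asymmetric oxidations would attack the geranyl alkenes first. A nucleophilic peroxide sees only the electron-poor enone. The precursor is achiral and flat; the forward reaction must select one enone face.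

15 from 4 and 13. The C2=C3 bond (flavanone numbering) is cut into methyl ketone 4 and aldehyde 13, two halves of similar size. The fluorine in 4, in place of a hydroxyl, prevents the chalcone from cyclising to a racemic flavanone.

4 from 3. The two acetal C–O bonds are cut, leading to the free diphenol 3. The forward step is a plain double O-alkylation.

3 from 1. The aryl–acetyl bond is cut, leading to 5-fluororesorcinol (1). The forward acylation must go para to one hydroxyl and ortho to the other. The two such positions are equivalent.

13 from 10. The formyl carbon is cut from the arene, leaving aryl bromide 10. The forward step is a halogen–lithium exchange and formylation, with no regiochemical question because only one bromine remains.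

10 from 6 and 7. The C5'–C1'' bond is cut into the symmetrical dibromide 6 and geranyl bromide (7). The first exchange on 6 has no regiochemical question, and 7 brings in the whole chain with its alkene geometry already set. The forward step must alkylate at the primary allylic carbon without transposition.

6 from 5. The two acetal C–O bonds are cut, leading to 4,6-dibromoresorcinol (5). The bromines fix the 1,2,4,5 pattern of ring B, so nothing depends on the regiochemistry of alkylating a free resorcinol.

## Roads not taken

Alternative 1: The cut runs through ring B itself, at C5'–C6' and C2'–C3', so that the arene is assembled around geranylacetone A1 as the chain carrier. In the forward key step KOt-Bu would promote Michael addition of the internal enolate of A1 to methyl acrylate A2 and then Claisen closure of the methyl group onto the ester, which gives 4-geranylcyclohexane-1,3-dione A3 in one operation. Aromatisation would give 4-geranylresorcinol A4 , which after protection and formylation would reach 13.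
- Merits: A1 and A2 are very cheap, there is no organolithium chemistry, and no SN2 versus SN2' question arises for the chain.
- Weak points: dehydrogenating A3 to A4 needs oxidants or halogenation–elimination conditions that threaten the two alkenes. Commercial A1 is often a mixture of alkene isomers. The route also does nothing for C2, so the epoxidation sequence would still be needed.
- Comparison: it is better on raw-material cost. The chosen plan offers a ring B whose substitution pattern is fixed by the bromines from the first step, in three operations, with no oxidation in the presence of the chain.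

Alternative 2: The cut is at C1''–C2'' and at the C3''–methyl bond, so that the C2''=C3'' alkene is made rather than bought. Cp2ZrCl2-catalysed addition of AlMe3 to 6-methylhept-5-en-1-yne A5 would give an (E)-alkenylaluminium species. This would couple in the same pot under Pd(PPh3)4 (zerovalent palladium) with methyl 5-(chloromethyl)-2,4-bis(tert-butyldimethylsilyloxy)benzoate A6 to give methyl 5-geranyl-2,4-bis(tert-butyldimethylsilyloxy)benzoate A7 as the ring B building block.
- Merits: syn carbometalation gives the E alkene cleanly, and the benzylic coupling cannot give an allylic transposition.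
- Weak points: A5 and A6 each need their own preparation. The ester of A7 must then be brought to the aldehyde oxidation level. Its aryl silyl ethers would not survive the hydroxide condensation, so a protecting-group change is added.
- Comparison: it is better if geometric purity of the chain were the limiting problem. The chosen plan relies on copper-mediated alpha-selective allylation with retention of geometry and is several steps shorter.

Alternative 3: The cut removes ring A, at C8–C8a, C7–C8, C5–C6 and C4a–C5, so that the arene is made last. Irradiation of the diazoacetyl dihydropyranone A8 would trigger a Wolff rearrangement to a ketene. (Triisopropylsilyloxy)acetylene A9 would then add to that ketene, and ring opening followed by six-electron electrocyclisation would give the 7-O-triisopropylsilyl 2',4'-bis(methoxymethyl) ether of kuwanon E A10 with a free 5-hydroxyl.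
- Merits: O1–C8a exists before the arene does, so no aldolate is ever exposed to base. C2 could come from an asymmetric hetero-Diels–Alder reaction of 13. The two ring A oxygens emerge differentiated.
- Weak points: A8 is a long way from 13, and A9 must be prepared as well. The C2 stereocentre of A8 is flanked by an electron-rich aryl group and a vinylogous ester and must survive the photochemical and thermal cascade. The ketene intermediates can also undergo [2+2] addition with the geranyl alkenes. The differentiation of O5 and O7 is of no use here because both end as free hydroxyls.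
- Comparison: it is better in avoiding the base-sensitive ring closure. The chosen plan buys ring A as an intact arene, with correspondingly fewer steps, and uses only classical operations.

Key step: step 7

Assumption: the Hoesch acylation of 1 is taken to occur para to a hydroxyl group (C4), as with resorcinol itself; the alternative position between the two hydroxyls is the only competitor.

Remark on descriptors: the carbon that becomes flavanone C2 is C3 of the propanone chain. It is R in epoxide 16 and S in 17, 18 and 19 without any spatial change, because removal of the neighbouring C–O bond alters the priority order.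

## Route

Step 1
Reactants: 1 5-fluororesorcinol (5-fluorobenzene-1,3-diol)
Product: 3 1-(2-fluoro-4,6-dihydroxyphenyl)ethan-1-one, via ketiminium chloride 2 (not isolated)
Conditions: MeCN, ZnCl2, HCl (g), Et2O, 0 °C; then H2O, reflux
Reagents that add atoms: acetonitrile CC#N; water O
Why: Hoesch acylation; the nitrilium electrophile attacks the position para to one hydroxyl and ortho to the other (the two such positions are equivalent), and the precipitated ketiminium salt 2 is hydrolysed to the ketone.

Step 2
Reactants: 3 1-(2-fluoro-4,6-dihydroxyphenyl)ethan-1-one
Product: 4 1-[2-fluoro-4,6-bis(methoxymethoxy)phenyl]ethan-1-one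
Conditions: NaH (2.2 equiv), MOMCl (2.4 equiv), DMF, 0 °C to rt
Reagents that add atoms: chloromethyl methyl ether COCCl
Why: Williamson-type O-alkylation of both phenoxides; NaH in DMF is used because the hydroxyl next to the carbonyl is hydrogen-bonded, and the phenols are far more acidic than the methyl ketone.

Step 3
Reactants: 5 4,6-dibromoresorcinol (4,6-dibromobenzene-1,3-diol)
Product: 6 1,5-dibromo-2,4-bis(methoxymethoxy)benzene
Conditions: NaH (2.2 equiv), MOMCl (2.4 equiv), THF–DMF, 0 °C to rt
Reagents that add atoms: chloromethyl methyl ether COCCl
Why: Williamson-type protection of both phenols as methoxymethyl ethers, which also serve as coordinating groups for the lithiations that follow.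

Step 4
Reactants: 6 1,5-dibromo-2,4-bis(methoxymethoxy)benzene; 7 geranyl bromide ((2E)-1-bromo-3,7-dimethylocta-2,6-diene)
Product: 10 1-bromo-5-[(2E)-3,7-dimethylocta-2,6-dienyl]-2,4-bis(methoxymethoxy)benzene, via aryllithium 8 (not isolated), via arylcopper 9 (not isolated)
Conditions: n-BuLi (1.0 equiv), THF, −78 °C; CuBr·SMe2, −78 to −40 °C; then 7, −40 °C to rt
Reagents that add atoms: none
Why: Bromine–lithium exchange stops after one bromine because the second sits on an aryllithium; transmetalation to monovalent copper then gives allylic substitution at the primary carbon of 7 with retention of the E alkene, since attack at the other allylic terminus would create a quaternary centre.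

Step 5
Reactants: 10 1-bromo-5-[(2E)-3,7-dimethylocta-2,6-dienyl]-2,4-bis(methoxymethoxy)benzene
Product: 13 5-[(2E)-3,7-dimethylocta-2,6-dienyl]-2,4-bis(methoxymethoxy)benzaldehyde, via aryllithium 11 (not isolated), via lithium hemiaminal alkoxide 12 (not isolated)
Conditions: n-BuLi (1.1 equiv), THF, −78 °C; DMF, −78 °C to rt; H2O
Reagents that add atoms: N,N-dimethylformamide CN(C)C=O
Why: Second bromine–lithium exchange followed by Bouveault-type formylation; the tetrahedral adduct 12 persists until the aqueous quench, so no second addition occurs, and exchange is much faster than deprotonation of the benzylic–allylic methylene at −78 °C.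

Step 6
Reactants: 4 1-[2-fluoro-4,6-bis(methoxymethoxy)phenyl]ethan-1-one; 13 5-[(2E)-3,7-dimethylocta-2,6-dienyl]-2,4-bis(methoxymethoxy)benzaldehyde
Product: 15 (E)-1-[2-fluoro-4,6-bis(methoxymethoxy)phenyl]-3-[5-geranyl-2,4-bis(methoxymethoxy)phenyl]prop-2-en-1-one, via racemic aldol 14 (not isolated)
Conditions: KOH, EtOH–H2O, 0 °C to rt
Reagents that add atoms: none
Why: Claisen–Schmidt condensation; the enolate of 4 adds to the non-enolisable aldehyde and E1cB loss of water from 14 gives the more stable E enone, which cannot cyclise because ring A carries fluorine and no free phenol.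

Step 7
Reactants: 15 (E)-1-[2-fluoro-4,6-bis(methoxymethoxy)phenyl]-3-[5-geranyl-2,4-bis(methoxymethoxy)phenyl]prop-2-en-1-one
Product: 16 (2S,3R)-2,3-epoxy-1-[2-fluoro-4,6-bis(methoxymethoxy)phenyl]-3-[5-geranyl-2,4-bis(methoxymethoxy)phenyl]propan-1-one
Conditions: poly-D-leucine, urea–H2O2, DBU, THF, 20 °C
Reagents that add atoms: hydrogen peroxide (as its urea adduct) OO
Why: Juliá–Colonna epoxidation, the peptide-catalysed asymmetric form of the Weitz–Scheffer reaction, whose closest known use is on chalcones including those with ortho-alkoxy groups on the aroyl ring. Hydroperoxide anion, formed from urea–H2O2 and DBU, adds to the beta carbon of the enone (the future flavanone C2) while the enone is hydrogen-bonded to the N-terminal NH groups of the helical peptide. The peroxy enolate then closes the oxirane by 3-exo-tet attack of the alpha carbon on the near peroxide oxygen with loss of hydroxide, and rotation in the enolate lets the E enone give the trans epoxide. The oxirane is the only ring formed and is not part of the target. Both new stereocentres are set by the catalyst helix: the D-configured polymer is the mirror image of the L polymer that gives the 2R,3S oxide from chalcone, so the 2S,3R oxide is expected, and the trans relationship follows from the enone geometry. The step needs enantioface selectivity, secured by the flat E enone bound in the chiral peptide, and chemoselectivity for the enone over the two geranyl alkenes, secured by the nucleophilic oxidant. The methoxymethyl ethers and the aryl fluoride are inert to peroxide and DBU at this temperature.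

Step 8
Reactants: 16 (2S,3R)-2,3-epoxy-1-[2-fluoro-4,6-bis(methoxymethoxy)phenyl]-3-[5-geranyl-2,4-bis(methoxymethoxy)phenyl]propan-1-one
Product: 17 (3S)-1-[2-fluoro-4,6-bis(methoxymethoxy)phenyl]-3-[5-geranyl-2,4-bis(methoxymethoxy)phenyl]-3-hydroxypropan-1-one
Conditions: SmI2 (2.2 equiv), THF–MeOH, −90 °C
Reagents that add atoms: none
Why: Reductive opening of an alpha,beta-epoxy ketone by divalent samarium; the ketyl fragments the adjacent C–O bond to an enolate that methanol protonates, while the beta C–O bond and its configuration are untouched and the alkenes, fluoride and acetals do not react at this temperature.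

Step 9
Reactants: 17 (3S)-1-[2-fluoro-4,6-bis(methoxymethoxy)phenyl]-3-[5-geranyl-2,4-bis(methoxymethoxy)phenyl]-3-hydroxypropan-1-one
Product: 18 (2S)-2-[5-geranyl-2,4-bis(methoxymethoxy)phenyl]-5,7-bis(methoxymethoxy)-2,3-dihydro-4H-chromen-4-one
Conditions: NaH (1.0 equiv), THF–DMF, 0 °C to rt; AcOH quench
Reagents that add atoms: none
Why: Intramolecular nucleophilic aromatic substitution; the alkoxide adds to the fluorinated carbon ortho to the carbonyl (the adduct is stabilised as an enolate) and fluoride leaves, closing six-membered ring C through O1–C8a with no bond at C2 broken, so the S configuration is retained. One equivalent of base at low temperature limits retro-aldol and E1cB pathways.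

Step 10
Reactants: 18 (2S)-2-[5-geranyl-2,4-bis(methoxymethoxy)phenyl]-5,7-bis(methoxymethoxy)-2,3-dihydro-4H-chromen-4-one
Product: 19 kuwanon E, (2S)-2-[5-geranyl-2,4-dihydroxyphenyl]-5,7-dihydroxy-2,3-dihydro-4H-chromen-4-one
Conditions: HCl (3 M aq), MeOH, 45 °C, stopped at full conversion
Reagents that add atoms: none
Why: Acid-catalysed transacetalisation of the four aryl methoxymethyl ethers to methanol, a standard unmasking for prenylated flavanones; dilute acid and short exposure are chosen to spare the geranyl alkenes and the benzylic C2–O1 bond.

## Compound list

1 | 5-fluororesorcinol | Oc1cc(O)cc(F)c1 | starting material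
2 | 1-(2-fluoro-4,6-dihydroxyphenyl)ethan-1-iminium chloride | CC(=[NH2+])c1c(F)cc(O)cc1O.[Cl-] | intermediate
3 | 1-(2-fluoro-4,6-dihydroxyphenyl)ethan-1-one | CC(=O)c1c(F)cc(O)cc1O | intermediate
4 | 1-[2-fluoro-4,6-bis(methoxymethoxy)phenyl]ethan-1-one | CC(=O)c1c(F)cc(OCOC)cc1OCOC | intermediate
5 | 4,6-dibromoresorcinol | Oc1cc(O)c(Br)cc1Br | starting material
6 | 1,5-dibromo-2,4-bis(methoxymethoxy)benzene | COCOc1cc(OCOC)c(Br)cc1Br | intermediate
7 | geranyl bromide | CC(C)=CCC/C(C)=C/CBr | starting material
8 | [5-bromo-2,4-bis(methoxymethoxy)phenyl]lithium | [Li]c1cc(Br)c(OCOC)cc1OCOC | intermediate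
9 | [5-bromo-2,4-bis(methoxymethoxy)phenyl]copper (monovalent copper) | [Cu]c1cc(Br)c(OCOC)cc1OCOC | intermediate
10 | 1-bromo-5-[(2E)-3,7-dimethylocta-2,6-dienyl]-2,4-bis(methoxymethoxy)benzene | CC(C)=CCC/C(C)=C/Cc1cc(Br)c(OCOC)cc1OCOC | intermediate
11 | [5-geranyl-2,4-bis(methoxymethoxy)phenyl]lithium | CC(C)=CCC/C(C)=C/Cc1cc([Li])c(OCOC)cc1OCOC | intermediate
12 | lithium (dimethylamino)[5-geranyl-2,4-bis(methoxymethoxy)phenyl]methanolate | CC(C)=CCC/C(C)=C/Cc1cc(C(O[Li])N(C)C)c(OCOC)cc1OCOC | intermediate
13 | 5-[(2E)-3,7-dimethylocta-2,6-dienyl]-2,4-bis(methoxymethoxy)benzaldehyde | CC(C)=CCC/C(C)=C/Cc1cc(C=O)c(OCOC)cc1OCOC | intermediate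
14 | racemic 1-[2-fluoro-4,6-bis(methoxymethoxy)phenyl]-3-[5-geranyl-2,4-bis(methoxymethoxy)phenyl]-3-hydroxypropan-1-one | CC(C)=CCC/C(C)=C/Cc1cc(C(O)CC(=O)c2c(F)cc(OCOC)cc2OCOC)c(OCOC)cc1OCOC | intermediate
15 | (E)-1-[2-fluoro-4,6-bis(methoxymethoxy)phenyl]-3-[5-geranyl-2,4-bis(methoxymethoxy)phenyl]prop-2-en-1-one | CC(C)=CCC/C(C)=C/Cc1cc(/C=C/C(=O)c2c(F)cc(OCOC)cc2OCOC)c(OCOC)cc1OCOC | intermediate
16 | (2S,3R)-2,3-epoxy-1-[2-fluoro-4,6-bis(methoxymethoxy)phenyl]-3-[5-geranyl-2,4-bis(methoxymethoxy)phenyl]propan-1-one | CC(C)=CCC/C(C)=C/Cc1cc([C@H]2O[C@@H]2C(=O)c3c(F)cc(OCOC)cc3OCOC)c(OCOC)cc1OCOC | intermediate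
17 | (3S)-1-[2-fluoro-4,6-bis(methoxymethoxy)phenyl]-3-[5-geranyl-2,4-bis(methoxymethoxy)phenyl]-3-hydroxypropan-1-one | CC(C)=CCC/C(C)=C/Cc1cc([C@@H](O)CC(=O)c2c(F)cc(OCOC)cc2OCOC)c(OCOC)cc1OCOC | intermediate
18 | (2S)-2-[5-geranyl-2,4-bis(methoxymethoxy)phenyl]-5,7-bis(methoxymethoxy)-2,3-dihydro-4H-chromen-4-one | CC(C)=CCC/C(C)=C/Cc1cc([C@@H]2CC(=O)c3c(OCOC)cc(OCOC)cc3O2)c(OCOC)cc1OCOC | intermediate
19 | kuwanon E | CC(C)=CCC/C(C)=C/Cc1cc([C@@H]2CC(=O)c3c(O)cc(O)cc3O2)c(O)cc1O | target

## Step count and risks

Total: 10 steps. Longest linear sequence: 8 steps (steps 3, 4, 5, 6, 7, 8, 9, 10 from 5).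

Step 7 (key step). Facial selectivity may be poor, or addition slow enough for the uncatalysed racemic epoxidation to compete. The aroyl ring has two ortho substituents and is twisted out of the enone plane, and the electron-rich ring B lowers the electrophilicity of the beta carbon. Fallback: from 15, enantioselective conjugate borylation with B2pin2 and MeOH, catalysed by CuCl (monovalent copper), NaOt-Bu and an enantiopure bisphosphine such as Tol-BINAP in the hand that delivers the S product. This would give (3S)-1-[2-fluoro-4,6-bis(methoxymethoxy)phenyl]-3-[5-geranyl-2,4-bis(methoxymethoxy)phenyl]-3-(4,4,5,5-tetramethyl-1,3,2-dioxaborolan-2-yl)propan-1-one F1. Stereoretentive oxidation of the C–B bond with NaBO3·4H2O in THF–water would then give 17. This joins the route at 17 and bypasses 16 and step 8.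

Step 9. The alkoxide may fragment by retro-aldol (racemisation on recombination) or dehydrate by E1cB before it closes the ring. Excess base may also open the product at C2. Fallback: from 17, silylation with Et3SiCl and imidazole to the triethylsilyl ether of 17 F2, then a catalytic amount of CsF in DMF. Fluoride unmasks the alkoxide only in small standing concentration, and the fluoride released by ring closure carries the chain on, so no stoichiometric base is ever present. The route is rejoined at 18.

Step 10. Protic acid may add the 4'-hydroxyl across the C2''=C3'' alkene, start cation–olefin cyclisation of the chain, or reversibly ionise the benzylic C2–O1 bond and erode the configuration. Fallback: from 18, acetal-to-silyl exchange with Me3SiOTf buffered by 2,2'-bipyridyl in MeCN at 0 °C, giving the tetrakis(trimethylsilyl) ether of kuwanon E F3. The aryl silyl ethers are then hydrolysed with water at neutral pH to 19.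

Step 8. The Lewis-acidic trivalent samarium may promote loss of the electron-rich benzylic hydroxyl, or the ketone may be over-reduced. Fallback: from 16, a two-electron pathway with the selenolate Na[PhSeB(OEt)3] (from PhSeSePh and NaBH4 in EtOH, buffered with AcOH, 0 °C). Selenolate opens the epoxide at the alpha carbon with inversion to the (2R,3R)-3-hydroxy-2-(phenylselanyl) ketone F4 (not isolated). A second selenolate removes selenium to give 17.

Step 6. Hydroxide or ethoxide may displace the carbonyl-activated fluoride, and the hindered ketone may add slowly. Fallback: from 4 and 13, a directed aldol (LiN(SiMe3)2, THF, −78 °C, then 13) with isolation of 14. Treatment with MsCl and Et3N then DBU in CH2Cl2 would eliminate through the racemic methanesulfonate of 14 F5 (not isolated) to 15.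

## Further compounds

F1 | step 7 | (3S)-1-[2-fluoro-4,6-bis(methoxymethoxy)phenyl]-3-[5-geranyl-2,4-bis(methoxymethoxy)phenyl]-3-(4,4,5,5-tetramethyl-1,3,2-dioxaborolan-2-yl)propan-1-one | CC(C)=CCC/C(C)=C/Cc1cc([C@@H](B2OC(C)(C)C(C)(C)O2)CC(=O)c3c(F)cc(OCOC)cc3OCOC)c(OCOC)cc1OCOC
F2 | step 9 | (3S)-1-[2-fluoro-4,6-bis(methoxymethoxy)phenyl]-3-[5-geranyl-2,4-bis(methoxymethoxy)phenyl]-3-(triethylsilyloxy)propan-1-one | CC(C)=CCC/C(C)=C/Cc1cc([C@@H](O[Si](CC)(CC)CC)CC(=O)c2c(F)cc(OCOC)cc2OCOC)c(OCOC)cc1OCOC
F3 | step 10 | (2S)-2-[5-geranyl-2,4-bis(trimethylsilyloxy)phenyl]-5,7-bis(trimethylsilyloxy)-2,3-dihydro-4H-chromen-4-one | CC(C)=CCC/C(C)=C/Cc1cc([C@@H]2CC(=O)c3c(O[Si](C)(C)C)cc(O[Si](C)(C)C)cc3O2)c(O[Si](C)(C)C)cc1O[Si](C)(C)C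
F4 | step 8 | (2R,3R)-1-[2-fluoro-4,6-bis(methoxymethoxy)phenyl]-3-[5-geranyl-2,4-bis(methoxymethoxy)phenyl]-3-hydroxy-2-(phenylselanyl)propan-1-one | CC(C)=CCC/C(C)=C/Cc1cc([C@@H](O)[C@@H]([Se]c2ccccc2)C(=O)c3c(F)cc(OCOC)cc3OCOC)c(OCOC)cc1OCOC
F5 | step 6 | racemic 3-[2-fluoro-4,6-bis(methoxymethoxy)phenyl]-1-[5-geranyl-2,4-bis(methoxymethoxy)phenyl]-3-oxopropyl methanesulfonate | CC(C)=CCC/C(C)=C/Cc1cc(C(OS(C)(=O)=O)CC(=O)c2c(F)cc(OCOC)cc2OCOC)c(OCOC)cc1OCOC
A1 | alternative 1 | geranylacetone, (5E)-6,10-dimethylundeca-5,9-dien-2-one | CC(C)=CCC/C(C)=C/CCC(C)=O
A2 | alternative 1 | methyl acrylate | C=CC(=O)OC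
A3 | alternative 1 | 4-geranylcyclohexane-1,3-dione | CC(C)=CCC/C(C)=C/CC1CCC(=O)CC1=O
A4 | alternative 1 | 4-geranylresorcinol | CC(C)=CCC/C(C)=C/Cc1ccc(O)cc1O
A5 | alternative 2 | 6-methylhept-5-en-1-yne | CC(C)=CCCC#C
A6 | alternative 2 | methyl 5-(chloromethyl)-2,4-bis(tert-butyldimethylsilyloxy)benzoate | COC(=O)c1cc(CCl)c(O[Si](C)(C)C(C)(C)C)cc1O[Si](C)(C)C(C)(C)C
A7 | alternative 2 | methyl 5-geranyl-2,4-bis(tert-butyldimethylsilyloxy)benzoate | CC(C)=CCC/C(C)=C/Cc1cc(C(=O)OC)c(O[Si](C)(C)C(C)(C)C)cc1O[Si](C)(C)C(C)(C)C
A8 | alternative 3 | (2S)-6-(diazoacetyl)-2-[5-geranyl-2,4-bis(methoxymethoxy)phenyl]-2,3-dihydro-4H-pyran-4-one | CC(C)=CCC/C(C)=C/Cc1cc([C@@H]2CC(=O)C=C(C(=O)C=[N+]=[N-])O2)c(OCOC)cc1OCOC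
A9 | alternative 3 | (triisopropylsilyloxy)acetylene | C#CO[Si](C(C)C)(C(C)C)C(C)C
A10 | alternative 3 | (2S)-7-O-triisopropylsilyl-2',4'-bis(methoxymethyl) ether of kuwanon E with free 5-hydroxyl | CC(C)=CCC/C(C)=C/Cc1cc([C@@H]2CC(=O)c3c(O)cc(O[Si](C(C)C)(C(C)C)C(C)C)cc3O2)c(OCOC)cc1OCOC
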